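A direct plan would build ring A by a Diels–Alder reaction of a 2,4-bis(silyloxy)pentadiene with citraconic anhydride and carry it on to the enone diester A1 and the allylic alcohol A2, would join A2 to a cyclohexenyl triflate by C–O coupling and Claisen rearrangement to give the dithianyl ketone A3, would allylate the unmasked formyl-bearing carbon to the bromoallyl keto aldehyde A4, would close the five-membered ring by radical cyclisation and would finally dealkylate the dimethyl ester A5.
Its three weakest steps would be these.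
(a) The cycloaddition would have to bond the nucleophilic CH2 terminus of the diene to the methyl-bearing carbon of citraconic anhydride; both partners are polarised the other way, so the regioisomer with the angular methyl on C5 instead of C4 would be expected.
(b) The palladium-catalysed etherification of an enol triflate with the hindered alcohol A2, in tandem with the Claisen shift, would be a C–O coupling without precedent, and the configuration of C9 would depend on a boat transition state.
(c) The last step would dealkylate two hindered methyl esters of A5 with excess thiolate, conditions under which the aldehyde could be attacked and C9, next to the C11 ketone and carrying ring A axial on ring C, could epimerise.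

Retrosynthesis: the last C–C bond cut is C9–C10 (bicyclic silyl enol ether plus ring A enone anhydride); the bicyclo[3.2.1]octane is cut at C8–C9 and C12–C13, and C16=C17 goes back to a ketone.
Enabling feature: C11=O is the middle atom of the bridge C9–C11–C12 and C16 is a latent carbonyl, so C11 and C16 are 1,5-related through C9–C8–C15 and 1,4-related through C12–C13. Ring C is therefore an acetoacetate unit spanning the α′-carbon (C13) and the β-carbon (C8) of a cyclopentenone, which is ring D.
Ring order: ring D is bought as a cyclopentenone; ring C is closed onto it by the key Michael addition (both bridgeheads, quaternary C8); ring A is made apart by a Hagemann-type annulation and joined last on the exo face of C9.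
The weak steps do not arise: the regiochemistry of ring A is fixed by the acceptor of a Michael/aldol annulation; C9–C10 comes from a Lewis-acid Michael addition in which each new centre is set by its own ring; the acids are carried as an anhydride that water opens, so the last step is an alcohol oxidation.

Key step: step 5

Numbering: ent-kaurane numbers are used throughout. Ring A is C1–C5 and C10 (C20 methyl on C10; C18 methyl and C19 carboxyl on C4; C6 carboxyl on C5). C9 links C10 to the bicyclo[3.2.1]octane, whose bridgeheads are C8 (bearing the formyl carbon C7) and C13 and whose bridges are C9–C11(=O)–C12, C15–C16(=C17) and C14. Ring C is C8, C9, C11, C12, C13, C14; ring D is C8, C14, C13, C16, C15.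

Assumption: in each of steps 5 and 9 whichever cinchona amine delivers the drawn configuration is taken, and C9 is treated as a kinetically set centre that no later step may enolise.

Step 1
Reactants: 1 ethyl 4-chloro-3-oxobutanoate
Product: 2 prop-2-en-1-yl 4-chloro-3-oxobutanoate
Conditions: allyl alcohol (3 equiv), PhMe, 110 °C, ethanol distilled off
Reagents that add atoms: prop-2-en-1-ol C=CCO
Why: Thermal transesterification of a β-keto ester through its acylketene, driven by removal of ethanol; no stereocentre.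

Step 2
Reactants: 2 prop-2-en-1-yl 4-chloro-3-oxobutanoate
Product: 3 prop-2-en-1-yl (2E)-4-chloro-3-methoxybut-2-enoate
Conditions: HC(OMe)3 (1.5 equiv), H2SO4 (cat.), 25 → 45 °C, volatiles distilled off
Reagents that add atoms: trimethyl orthoformate COC(OC)OC
Why: Acid-catalysed enol ether formation (ketalisation, loss of methanol) masks the acidic methylene, so that the γ-chloride can serve as an acetoacetate γ-cation equivalent; the (E)-isomer is the usual product.

Step 3
Reactants: 4 3-(hydroxymethyl)cyclopent-2-en-1-one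
Product: 5 3-({[tert-butyl(dimethyl)silyl]oxy}methyl)cyclopent-2-en-1-one
Conditions: TBSCl, imidazole, DMF, 0 → 25 °C
Reagents that add atoms: tert-butyl(chloro)dimethylsilane CC(C)(C)[Si](C)(C)Cl
Why: Silylation of the primary alcohol; C7 is carried at the alcohol level until the last step.

Step 4
Reactants: 5 3-({[tert-butyl(dimethyl)silyl]oxy}methyl)cyclopent-2-en-1-one; 3 prop-2-en-1-yl (2E)-4-chloro-3-methoxybut-2-enoate
Product: 7 prop-2-en-1-yl 4-[4-({[tert-butyl(dimethyl)silyl]oxy}methyl)-2-oxocyclopent-3-en-1-yl]-3-oxobutanoate (racemic at C13), via methyl enol ether 6 (not isolated)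
Conditions: LDA, THF, −78 °C; 3, NaI (cat.), DMPU, −78 → −20 °C; then 5% aq. oxalic acid, THF, 25 °C
Reagents that add atoms: water O
Why: Kinetic deprotonation of the 3-substituted cyclopentenone at C13 (α′) and SN2 alkylation by the activated chloride, then hydrolysis of the enol ether to the β-keto ester; C13 is formed racemic and is equilibrated in step 5.

Step 5
Reactants: 7 prop-2-en-1-yl 4-[4-({[tert-butyl(dimethyl)silyl]oxy}methyl)-2-oxocyclopent-3-en-1-yl]-3-oxobutanoate
Product: 8 prop-2-en-1-yl (1R,5S)-1-({[tert-butyl(dimethyl)silyl]oxy}methyl)-3,6-dioxobicyclo[3.2.1]octane-2-carboxylate (C2 unassigned, partly enolised)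
Conditions: 9-amino-9-deoxy-epi-quinine or 9-amino-9-deoxy-epi-quinidine (20 mol%, whichever pseudoenantiomer delivers the (1R,5S) product), 2-fluorobenzoic acid (40 mol%), PhMe, 40 °C
Reagents that add atoms: none
Why: Proposed new method: the primary amine condenses with the C16 ketone to an iminium ion, which epimerises C13 through the cross-conjugated dienamine and makes C8 electrophilic, while the protonated quinuclidine holds the enol of the β-keto ester so that C9 adds to C8 and hydrolysis returns the catalyst. The closest known reactions are primary-amine (iminium) catalysed Michael additions of 1,3-dicarbonyl compounds to cyclic enones and the base-mediated alkylation–Michael ("double Michael") annulations of cycloalkenone α′-enolates to bridged bicycles. Ring C closes by 6-exo-trig attack of C9 on C8; because the three-atom tether on C13 can reach C8 only from its own face, the closure is necessarily bridged and gives the bicyclo[3.2.1]octane with C14 as the one-carbon bridge. C8 (quaternary) and C13 are therefore set together: the catalyst selects the enone face and hence the C13 epimer that cyclises, the other epimer being fed in by dienamine equilibration (dynamic kinetic resolution), while C9 stays labile as a β-keto ester centre and is set only in step 11. The step needs conjugate attack at C8 rather than reversible 1,2-addition at C16, and it needs face selection, which the rigid iminium ion pair on the cinchona scaffold should secure.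

Step 6
Reactants: 8 prop-2-en-1-yl (1R,5S)-1-({[tert-butyl(dimethyl)silyl]oxy}methyl)-3,6-dioxobicyclo[3.2.1]octane-2-carboxylate
Product: 9 prop-2-en-1-yl (1R,5S)-1-({[tert-butyl(dimethyl)silyl]oxy}methyl)-6-methylidene-3-oxobicyclo[3.2.1]octane-2-carboxylate (C2 unassigned)
Conditions: Ph3PCH3Br (3.2 equiv), KOtBu (3.0 equiv), THF, 0 → 25 °C; aq. NH4Cl
Reagents that add atoms: methyltriphenylphosphonium bromide C[P+](c1ccccc1)(c1ccccc1)c1ccccc1.[Br-]
Why: Wittig methylenation of the C16 ketone; the first equivalent of ylide turns the β-keto ester into its enolate, which shields C11 and blocks retro-Michael opening, and the bridgehead centres cannot epimerise.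

Step 7
Reactants: 9 prop-2-en-1-yl (1R,5S)-1-({[tert-butyl(dimethyl)silyl]oxy}methyl)-6-methylidene-3-oxobicyclo[3.2.1]octane-2-carboxylate
Product: 11 tert-butyl(dimethyl)({(1R,5S)-6-methylidene-3-[(trimethylsilyl)oxy]bicyclo[3.2.1]oct-2-en-1-yl}methoxy)silane, via trimethylsilyl ester 10 (not isolated)
Conditions: Pd(PPh3)4 (3 mol%), Et2NSiMe3 (1.5 equiv), THF, 25 °C; then PhMe, 90 °C
Reagents that add atoms: N,N-diethyl-1,1,1-trimethylsilanamine CCN(CC)[Si](C)(C)C
Why: Allyl transfer from the ester to the silylamine through a π-allyl complex of zerovalent palladium gives the trimethylsilyl β-keto ester, whose thermal decarboxylation through a six-membered transition state moves silicon to the C11 oxygen and leaves the double bond at C9=C11 only (regiospecific enol ether).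

Step 8
Reactants: 12 tert-butyl 2-oxopropanoate; 13 tert-butyl 3-oxobutanoate
Product: 14 di-tert-butyl 2-acetyl-3-methylbut-2-enedioate (E/Z mixture)
Conditions: piperidine (10 mol%), AcOH (10 mol%), PhH, 80 °C, Dean–Stark trap
Reagents that add atoms: none
Why: Knoevenagel condensation of the activated ketone with the β-keto ester gives the tetrasubstituted, triply activated alkene; the geometric isomers interconvert under amine catalysis (reversible conjugate addition), so the mixture serves.

Step 9
Reactants: 14 di-tert-butyl 2-acetyl-3-methylbut-2-enedioate; 15 acetone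
Product: 17 di-tert-butyl (1R)-1,3-dimethyl-5-oxocyclohex-3-ene-1,2-dicarboxylate (C2 epimers), via Michael adduct 16 (not isolated)
Conditions: 9-amino-9-deoxy-epi-quinine or 9-amino-9-deoxy-epi-quinidine (20 mol%, the pseudoenantiomer that leads to (1R)-17), 4-nitrobenzoic acid (40 mol%), acetone, 25 °C; then pyrrolidine, AcOH, 50 °C
Reagents that add atoms: none
Why: Enamine Michael addition of acetone to C4, the carbon of the alkylidene acetoacetate whose attack gives the doubly stabilised anion, sets the quaternary C4 under catalyst control, and a Hagemann-type aldol condensation (acetone methyl onto the acetyl carbonyl) closes ring A with its regiochemistry fixed; C5 stays epimerisable.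

Step 10
Reactants: 17 di-tert-butyl (1R)-1,3-dimethyl-5-oxocyclohex-3-ene-1,2-dicarboxylate
Product: 19 (3aR,7aS)-3a,7-dimethyl-3a,7a-dihydro-2-benzofuran-1,3,5(4H)-trione, via diacid 18 (not isolated)
Conditions: TFA, CH2Cl2, 25 °C; evaporate; Ac2O, 40 °C
Reagents that add atoms: none
Why: Acidolysis of both tert-butyl esters and closure of the five-membered anhydride, which only the cis-diacid can form; C5 (α to the carboxyl and γ to the enone) equilibrates through the mixed anhydride, so C5 is set cis to C19.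

Step 11
Reactants: 11 tert-butyl(dimethyl)({(1R,5S)-6-methylidene-3-[(trimethylsilyl)oxy]bicyclo[3.2.1]oct-2-en-1-yl}methoxy)silane; 19 (3aR,7aS)-3a,7-dimethyl-3a,7a-dihydro-2-benzofuran-1,3,5(4H)-trione
Product: 21 (1R,2S,3S)-3-[(1R,2S,5S)-1-({[tert-butyl(dimethyl)silyl]oxy}methyl)-6-methylidene-3-oxobicyclo[3.2.1]octan-2-yl]-1,3-dimethyl-5-oxocyclohexane-1,2-dicarboxylic acid, via anhydride 20 (not isolated)
Conditions: TiCl4 (1.1 equiv), CH2Cl2, −78 → −40 °C; then THF/H2O, NaHCO3, 25 °C; 1 M HCl to pH 3
Reagents that add atoms: water O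
Why: Mukaiyama–Michael addition of the enol ether carbon C9 to C10 of the titanium-bound enone: C9 reacts on the face anti to the C15–C16 bridge (axial, exo attack, as in C2 functionalisation of bicyclo[3.2.1]octan-3-one enolates) and C10 on the convex face of the cis-fused anhydride, anti to C19 and C6, so each new centre is set by its own ring; water then opens the anhydride.

Step 12
Reactants: 21 (1R,2S,3S)-3-[(1R,2S,5S)-1-({[tert-butyl(dimethyl)silyl]oxy}methyl)-6-methylidene-3-oxobicyclo[3.2.1]octan-2-yl]-1,3-dimethyl-5-oxocyclohexane-1,2-dicarboxylic acid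
Product: 23 (1R,2S,3S)-3-[(1R,2S,5S)-1-({[tert-butyl(dimethyl)silyl]oxy}methyl)-6-methylidene-3-oxobicyclo[3.2.1]octan-2-yl]-1,3-dimethylcyclohexane-1,2-dicarboxylic acid, via tosylhydrazone 22 (not isolated)
Conditions: TsNHNH2 (1.05 equiv), EtOH, 25 °C; evaporate; catecholborane (4 equiv), CHCl3, 0 °C; NaOAc·3H2O, 60 °C
Reagents that add atoms: none
Why: The unhindered ring A ketone (C2) forms the tosylhydrazone while C11, flanked by C9 and its two quaternary neighbours, should not; hydride addition, loss of sulfinate and of N2 (tosylhydrazone reduction) then leave CH2 without a base strong enough to enolise C11.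

Step 13
Reactants: 23 (1R,2S,3S)-3-[(1R,2S,5S)-1-({[tert-butyl(dimethyl)silyl]oxy}methyl)-6-methylidene-3-oxobicyclo[3.2.1]octan-2-yl]-1,3-dimethylcyclohexane-1,2-dicarboxylic acid
Product: 24 (1R,2S,3S)-3-[(1R,2S,5S)-1-(hydroxymethyl)-6-methylidene-3-oxobicyclo[3.2.1]octan-2-yl]-1,3-dimethylcyclohexane-1,2-dicarboxylic acid
Conditions: HF·pyridine, THF, 0 → 25 °C
Reagents that add atoms: none
Why: Fluoride cleavage of the silyl ether under weakly acidic conditions; acids, ketone and alkene are inert and C9 is not enolised.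

Step 14
Reactants: 24 (1R,2S,3S)-3-[(1R,2S,5S)-1-(hydroxymethyl)-6-methylidene-3-oxobicyclo[3.2.1]octan-2-yl]-1,3-dimethylcyclohexane-1,2-dicarboxylic acid
Product: 25 (1R,2S,3S)-3-[(1R,2S,5S)-1-formyl-6-methylidene-3-oxobicyclo[3.2.1]octan-2-yl]-1,3-dimethylcyclohexane-1,2-dicarboxylic acid (target)
Conditions: Dess–Martin periodinane (1.3 equiv), CH2Cl2, 0 → 25 °C
Reagents that add atoms: none
Why: Oxidation of the neopentyl primary alcohol to the non-enolisable aldehyde under neutral conditions, which should spare the free acids, the exocyclic alkene and the C9 centre.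

**Compound list**
1 | ethyl 4-chloro-3-oxobutanoate | CCOC(=O)CC(=O)CCl | starting material
2 | prop-2-en-1-yl 4-chloro-3-oxobutanoate | C=CCOC(=O)CC(=O)CCl | intermediate
3 | prop-2-en-1-yl (2E)-4-chloro-3-methoxybut-2-enoate | CO/C(CCl)=C/C(=O)OCC=C | intermediate
4 | 3-(hydroxymethyl)cyclopent-2-en-1-one | O=C1C=C(CO)CC1 | starting material
5 | 3-({[tert-butyl(dimethyl)silyl]oxy}methyl)cyclopent-2-en-1-one | O=C1C=C(CO[Si](C)(C)C(C)(C)C)CC1 | intermediate
6 | prop-2-en-1-yl (2E)-4-[4-({[tert-butyl(dimethyl)silyl]oxy}methyl)-2-oxocyclopent-3-en-1-yl]-3-methoxybut-2-enoate (racemic) | O=C1C=C(CO[Si](C)(C)C(C)(C)C)CC1C\C(OC)=C/C(=O)OCC=C | intermediate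
7 | prop-2-en-1-yl 4-[4-({[tert-butyl(dimethyl)silyl]oxy}methyl)-2-oxocyclopent-3-en-1-yl]-3-oxobutanoate (racemic at C13) | O=C1C=C(CO[Si](C)(C)C(C)(C)C)CC1CC(=O)CC(=O)OCC=C | intermediate
8 | prop-2-en-1-yl (1R,5S)-1-({[tert-butyl(dimethyl)silyl]oxy}methyl)-3,6-dioxobicyclo[3.2.1]octane-2-carboxylate (C2 unassigned) | O=C1C[C@]2(CO[Si](C)(C)C(C)(C)C)C[C@H]1CC(=O)C2C(=O)OCC=C | intermediate
9 | prop-2-en-1-yl (1R,5S)-1-({[tert-butyl(dimethyl)silyl]oxy}methyl)-6-methylidene-3-oxobicyclo[3.2.1]octane-2-carboxylate (C2 unassigned) | C=C1C[C@]2(CO[Si](C)(C)C(C)(C)C)C[C@H]1CC(=O)C2C(=O)OCC=C | intermediate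
10 | trimethylsilyl (1R,5S)-1-({[tert-butyl(dimethyl)silyl]oxy}methyl)-6-methylidene-3-oxobicyclo[3.2.1]octane-2-carboxylate | C=C1C[C@]2(CO[Si](C)(C)C(C)(C)C)C[C@H]1CC(=O)C2C(=O)O[Si](C)(C)C | intermediate
11 | tert-butyl(dimethyl)({(1R,5S)-6-methylidene-3-[(trimethylsilyl)oxy]bicyclo[3.2.1]oct-2-en-1-yl}methoxy)silane | C=C1C[C@]2(CO[Si](C)(C)C(C)(C)C)C[C@H]1CC(O[Si](C)(C)C)=C2 | intermediate
12 | tert-butyl 2-oxopropanoate | CC(=O)C(=O)OC(C)(C)C | starting material
13 | tert-butyl 3-oxobutanoate | CC(=O)CC(=O)OC(C)(C)C | starting material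
14 | di-tert-butyl 2-acetyl-3-methylbut-2-enedioate (E/Z mixture) | CC(=O)C(C(=O)OC(C)(C)C)=C(C)C(=O)OC(C)(C)C | intermediate
15 | acetone | CC(C)=O | starting material
16 | di-tert-butyl (2R)-3-acetyl-2-methyl-2-(2-oxopropyl)butanedioate (C3 epimers) | CC(=O)C[C@@](C)(C(=O)OC(C)(C)C)C(C(C)=O)C(=O)OC(C)(C)C | intermediate
17 | di-tert-butyl (1R)-1,3-dimethyl-5-oxocyclohex-3-ene-1,2-dicarboxylate (C2 epimers) | CC1=CC(=O)C[C@@](C)(C(=O)OC(C)(C)C)C1C(=O)OC(C)(C)C | intermediate
18 | (1R)-1,3-dimethyl-5-oxocyclohex-3-ene-1,2-dicarboxylic acid (C2 epimers) | CC1=CC(=O)C[C@@](C)(C(=O)O)C1C(=O)O | intermediate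
19 | (3aR,7aS)-3a,7-dimethyl-3a,7a-dihydro-2-benzofuran-1,3,5(4H)-trione | CC1=CC(=O)C[C@@]2(C)C(=O)OC(=O)[C@@H]12 | intermediate
20 | cyclic anhydride (C19–O–C6) of 21, the primary Michael adduct | C=C1C[C@]2(CO[Si](C)(C)C(C)(C)C)C[C@H]1CC(=O)[C@H]2[C@]1(C)CC(=O)C[C@@]3(C)C(=O)OC(=O)[C@@H]13 | intermediate
21 | (1R,2S,3S)-3-[(1R,2S,5S)-1-({[tert-butyl(dimethyl)silyl]oxy}methyl)-6-methylidene-3-oxobicyclo[3.2.1]octan-2-yl]-1,3-dimethyl-5-oxocyclohexane-1,2-dicarboxylic acid | C=C1C[C@]2(CO[Si](C)(C)C(C)(C)C)C[C@H]1CC(=O)[C@H]2[C@]1(C)CC(=O)C[C@@](C)(C(=O)O)[C@H]1C(=O)O | intermediate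
22 | 4-methylbenzenesulfonylhydrazone of 21 at the ring A ketone (C2) | C=C1C[C@]2(CO[Si](C)(C)C(C)(C)C)C[C@H]1CC(=O)[C@H]2[C@]1(C)CC(=NNS(=O)(=O)c3ccc(C)cc3)C[C@@](C)(C(=O)O)[C@H]1C(=O)O | intermediate
23 | (1R,2S,3S)-3-[(1R,2S,5S)-1-({[tert-butyl(dimethyl)silyl]oxy}methyl)-6-methylidene-3-oxobicyclo[3.2.1]octan-2-yl]-1,3-dimethylcyclohexane-1,2-dicarboxylic acid | C=C1C[C@]2(CO[Si](C)(C)C(C)(C)C)C[C@H]1CC(=O)[C@H]2[C@]1(C)CCC[C@@](C)(C(=O)O)[C@H]1C(=O)O | intermediate
24 | (1R,2S,3S)-3-[(1R,2S,5S)-1-(hydroxymethyl)-6-methylidene-3-oxobicyclo[3.2.1]octan-2-yl]-1,3-dimethylcyclohexane-1,2-dicarboxylic acid | C=C1C[C@]2(CO)C[C@H]1CC(=O)[C@H]2[C@]1(C)CCC[C@@](C)(C(=O)O)[C@H]1C(=O)O | intermediate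
25 | (1R,2S,3S)-3-[(1R,2S,5S)-1-formyl-6-methylidene-3-oxobicyclo[3.2.1]octan-2-yl]-1,3-dimethylcyclohexane-1,2-dicarboxylic acid (CNP0408869.1) | C=C1C[C@]2(C=O)C[C@H]1CC(=O)[C@H]2[C@]1(C)CCC[C@@](C)(C(=O)O)[C@H]1C(=O)O | target

Total step count: 14. Longest linear sequence: 10 steps (steps 1, 2, 4, 5, 6, 7, 11, 12, 13, 14).

Steps most likely to fail:

Step 5 (Proposed new method). Epimerisation of C13 through the dienamine may be too slow, so that only one enantiomer of 7 cyclises, or the amine may be tied up as an enaminone of the β-keto ester and give poor face selection. The fallback uses known chemistry, sets out from 5 and comes back at 8. Compound 5 would be condensed with (2S)-2-(methoxymethyl)pyrrolidin-1-amine to the hydrazone 3-({[tert-butyl(dimethyl)silyl]oxy}methyl)-N-[(2S)-2-(methoxymethyl)pyrrolidin-1-yl]cyclopent-2-en-1-imine F1. Its aza-enolate (LDA, THF, −95 °C) would be alkylated with 3 to prop-2-en-1-yl (2E)-4-[(1S)-4-({[tert-butyl(dimethyl)silyl]oxy}methyl)-2-{[(2S)-2-(methoxymethyl)pyrrolidin-1-yl]imino}cyclopent-3-en-1-yl]-3-methoxybut-2-enoate F2, in which the auxiliary sets C13 (the (2R)-hydrazine would be used if the sense were opposite). Aqueous oxalic acid would cleave hydrazone and enol ether to prop-2-en-1-yl 4-[(1S)-4-({[tert-butyl(dimethyl)silyl]oxy}methyl)-2-oxocyclopent-3-en-1-yl]-3-oxobutanoate F3, the single C13 enantiomer of 7. Catalytic DBU (MeCN, 0 °C) deprotonates only the β-keto ester, and since the tether reaches C8 from one face only, F3 should close to 8 without loss of configuration.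

Step 11. Congestion at C9 (next to quaternary C8) and at C10 (becoming quaternary) may stop the addition, so that 11 is merely desilylated and the regiochemistry of the enol ether is lost. The fallback is an intramolecular sigmatropic route; it sets out from 8 and 19 and comes back at 23. Compound 19 would be reduced at C2 ((S)-2-methyl-CBS-oxazaborolidine (20 mol%), catecholborane, PhMe, −78 °C; the enantiomeric catalyst if the sense were opposite) to (3aR,5R,7aS)-5-hydroxy-3a,7-dimethyl-3a,4,5,7a-tetrahydro-2-benzofuran-1,3-dione F4, with the hydroxyl trans to the anhydride ring. Heating 8 with F4 (PhMe, 110 °C, allyl alcohol distilled off) would exchange the ester through the acylketene and give the β-keto ester (3aR,5R,7aS)-3a,7-dimethyl-1,3-dioxo-1,3,3a,4,5,7a-hexahydro-2-benzofuran-5-yl (1R,5S)-1-({[tert-butyl(dimethyl)silyl]oxy}methyl)-3,6-dioxobicyclo[3.2.1]octane-2-carboxylate F5. At 170 °C (xylene) its enol would undergo the Carroll rearrangement, which forms C9–C10 on the ring A face that carried the oxygen, and loss of CO2 would leave the ketone F6, the C16-oxo, ring A 1,2-didehydro analogue of 20 without the C2 carbonyl. In this sequence C9 is set only when the enol left by decarboxylation ketonises, so the rearrangement does not secure it: the C9 epimers of F6 would be separated and the unwanted one re-equilibrated (TsOH, PhMe, 80 °C). H2 over Pd/C (EtOAc) would saturate C1=C2 to the saturated anhydride F7. The Lombardo reagent (Zn, CH2Br2, TiCl4, THF/CH2Cl2, 0 °C), which is not basic and should leave C9 alone, would methylenate the less hindered C16 ketone to the methylidene anhydride F8, the cyclic anhydride of 23. Aqueous THF with NaHCO3, then acid to pH 3, would open F8 to 23.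

Step 7. Traces of proton sources would desilylate 10 to the free β-keto acid, which decarboxylates to the ketone and loses the regiochemistry of the enol ether. The fallback sets out from 9 and comes back at 11. Pd(PPh3)4 and morpholine (THF, 0 °C) would give the β-keto acid (1R,5S)-1-({[tert-butyl(dimethyl)silyl]oxy}methyl)-6-methylidene-3-oxobicyclo[3.2.1]octane-2-carboxylic acid F9. N-Bromosuccinimide (CH2Cl2, 0 °C) would effect decarboxylative bromination to the α-bromo ketone (1S,5S)-2-bromo-1-({[tert-butyl(dimethyl)silyl]oxy}methyl)-6-methylidenebicyclo[3.2.1]octan-3-one F10. Zinc dust with Me3SiCl (MeCN, 25 °C) would convert F10 regiospecifically into 11.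

Further compounds
F1 | step 5 | 3-({[tert-butyl(dimethyl)silyl]oxy}methyl)-N-[(2S)-2-(methoxymethyl)pyrrolidin-1-yl]cyclopent-2-en-1-imine | COC[C@@H]1CCCN1N=C1C=C(CO[Si](C)(C)C(C)(C)C)CC1
F2 | step 5 | prop-2-en-1-yl (2E)-4-[(1S)-4-({[tert-butyl(dimethyl)silyl]oxy}methyl)-2-{[(2S)-2-(methoxymethyl)pyrrolidin-1-yl]imino}cyclopent-3-en-1-yl]-3-methoxybut-2-enoate | COC[C@@H]1CCCN1N=C1C=C(CO[Si](C)(C)C(C)(C)C)C[C@H]1C\C(OC)=C/C(=O)OCC=C
F3 | step 5 | prop-2-en-1-yl 4-[(1S)-4-({[tert-butyl(dimethyl)silyl]oxy}methyl)-2-oxocyclopent-3-en-1-yl]-3-oxobutanoate | O=C1C=C(CO[Si](C)(C)C(C)(C)C)C[C@H]1CC(=O)CC(=O)OCC=C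
F4 | step 11 | (3aR,5R,7aS)-5-hydroxy-3a,7-dimethyl-3a,4,5,7a-tetrahydro-2-benzofuran-1,3-dione | CC1=C[C@H](O)C[C@@]2(C)C(=O)OC(=O)[C@@H]12
F5 | step 11 | (3aR,5R,7aS)-3a,7-dimethyl-1,3-dioxo-1,3,3a,4,5,7a-hexahydro-2-benzofuran-5-yl (1R,5S)-1-({[tert-butyl(dimethyl)silyl]oxy}methyl)-3,6-dioxobicyclo[3.2.1]octane-2-carboxylate | O=C1C[C@]2(CO[Si](C)(C)C(C)(C)C)C[C@H]1CC(=O)C2C(=O)O[C@H]1C=C(C)[C@@H]3C(=O)OC(=O)[C@]3(C)C1
F6 | step 11 | Carroll product: cyclic anhydride of (1R,2S,3S)-3-[(1R,2S,5S)-1-({[tert-butyl(dimethyl)silyl]oxy}methyl)-3,6-dioxobicyclo[3.2.1]octan-2-yl]-1,3-dimethylcyclohex-4-ene-1,2-dicarboxylic acid | O=C1C[C@]2(CO[Si](C)(C)C(C)(C)C)C[C@H]1CC(=O)[C@H]2[C@]1(C)C=CC[C@@]3(C)C(=O)OC(=O)[C@@H]13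
F7 | step 11 | cyclic anhydride of (1R,2S,3S)-3-[(1R,2S,5S)-1-({[tert-butyl(dimethyl)silyl]oxy}methyl)-3,6-dioxobicyclo[3.2.1]octan-2-yl]-1,3-dimethylcyclohexane-1,2-dicarboxylic acid | O=C1C[C@]2(CO[Si](C)(C)C(C)(C)C)C[C@H]1CC(=O)[C@H]2[C@]1(C)CCC[C@@]3(C)C(=O)OC(=O)[C@@H]13
F8 | step 11 | cyclic anhydride of (1R,2S,3S)-3-[(1R,2S,5S)-1-({[tert-butyl(dimethyl)silyl]oxy}methyl)-6-methylidene-3-oxobicyclo[3.2.1]octan-2-yl]-1,3-dimethylcyclohexane-1,2-dicarboxylic acid | C=C1C[C@]2(CO[Si](C)(C)C(C)(C)C)C[C@H]1CC(=O)[C@H]2[C@]1(C)CCC[C@@]3(C)C(=O)OC(=O)[C@@H]13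
F9 | step 7 | (1R,5S)-1-({[tert-butyl(dimethyl)silyl]oxy}methyl)-6-methylidene-3-oxobicyclo[3.2.1]octane-2-carboxylic acid | C=C1C[C@]2(CO[Si](C)(C)C(C)(C)C)C[C@H]1CC(=O)C2C(=O)O
F10 | step 7 | (1S,5S)-2-bromo-1-({[tert-butyl(dimethyl)silyl]oxy}methyl)-6-methylidenebicyclo[3.2.1]octan-3-one | C=C1C[C@]2(CO[Si](C)(C)C(C)(C)C)C[C@H]1CC(=O)C2Br
A1 | direct plan | dimethyl (1R,2S)-1,3-dimethyl-5-oxocyclohex-3-ene-1,2-dicarboxylate (racemic) | CC1=CC(=O)C[C@@](C)(C(=O)OC)[C@H]1C(=O)OC
A2 | direct plan | dimethyl (1R,2S,5R)-5-hydroxy-1,3-dimethylcyclohex-3-ene-1,2-dicarboxylate | CC1=C[C@H](O)C[C@@](C)(C(=O)OC)[C@H]1C(=O)OC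
A3 | direct plan | dimethyl (1R,2S,3S)-3-[(1R)-2-(1,3-dithian-2-yl)-6-oxocyclohexyl]-1,3-dimethylcyclohex-4-ene-1,2-dicarboxylate | C1CSC(SC1)C2CCCC(=O)[C@H]2[C@]3(C)C=CC[C@@](C)(C(=O)OC)[C@H]3C(=O)OC
A4 | direct plan | dimethyl (1R,2S,3S)-3-[(1S,2R)-2-(2-bromoprop-2-en-1-yl)-2-formyl-6-oxocyclohexyl]-1,3-dimethylcyclohexane-1,2-dicarboxylate | C=C(Br)C[C@]1(C=O)CCCC(=O)[C@H]1[C@]2(C)CCC[C@@](C)(C(=O)OC)[C@H]2C(=O)OC
A5 | direct plan | dimethyl (1R,2S,3S)-3-[(1R,2S,5S)-1-formyl-6-methylidene-3-oxobicyclo[3.2.1]octan-2-yl]-1,3-dimethylcyclohexane-1,2-dicarboxylate | C=C1C[C@]2(C=O)C[C@H]1CC(=O)[C@H]2[C@]1(C)CCC[C@@](C)(C(=O)OC)[C@H]1C(=O)OC
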